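**Plan**
- Retrosynthesis cuts the C1–C13' bond between the two germacranolide halves, then in each half the lactone O–C8 bond (back to a ring C8=C9 olefin next to a C10–C1 oxirane), the C8=C9 ring olefin and the C6–C7 bond.
- Forward: geranyl acetate gives a vinyl-oxirane enal. Allene hydroboration–allylboration (C6–C7) and ring-closing metathesis (C8=C9) build each ten-membered ring, and a palladium-triggered lactonisation closes each γ-lactone. The halves are joined last by an allyl–alkyl Negishi-type coupling, followed by desilylation.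
- Enabling feature: in both halves the lactone oxygen sits on allylic C8 of a (Z)-C8–C9=C10–C1 unit whose far end C1 carries O (unit B) or C13' (unit A). This 1,4-difunctionalised 2-ene inside the ten-membered ring is the retron of an allylpalladium species made from a ring vinyl oxirane.
- Stereochemistry: one Shi epoxidation sets the oxirane (later C10/C1). Reagent-controlled allylboration sets C6/C7 (syn for unit B, anti for unit A). C8 and the (Z)-C9=C10 olefin are relayed from the oxirane in the lactonisation. The released C1 carbinol is inverted (Mitsunobu in unit B, C–C coupling in unit A). C11' comes from enolate alkylation anti to C6'.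

Key step: step 9

Remark (locants): germacrane numbering for each ten-membered ring (C1–C10; methyls on C4 and C10; carbinol C6; C7 bears C11–C12; C8 bears the lactone oxygen). Unit A is the α-methylene lactone half, unit B (primed) the saturated lactone half; C13' is the CH2 linking C11' to C1.
Remark (assumption): ring-closing metathesis is taken to give the (8Z)-cyclodecadiene, because the ring already holds an E-olefin and a trans-oxirane. The stereochemical bookkeeping after steps 9 and 16 (lactone O–C8 and O–C1 trans across the new olefin) rests on this.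

**Step 1**
Reactants: 1 geranyl acetate
Product: 2 (2E,6E)-3,7-dimethyl-8-oxoocta-2,6-dien-1-yl acetate
Conditions: SeO2 (1.2 equiv), EtOH, reflux
Reagents that add atoms: selenium dioxide, O=[Se]=O
Why: Riley allylic oxidation (ene reaction then [2,3]-shift) should attack the electron-rich terminal olefin at its (E)-methyl group and run on to the (E)-enal, the C2=C3 olefin being deactivated by the allylic acetate.

**Step 2**
Reactants: 2 (2E,6E)-3,7-dimethyl-8-oxoocta-2,6-dien-1-yl acetate
Product: 3 (2E,6E)-3,7-dimethylnona-2,6,8-trien-1-yl acetate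
Conditions: Ph3PCH3Br, KN(SiMe3)2, THF, −78 → 0 °C
Reagents that add atoms: methyltriphenylphosphonium bromide, C[P+](c1ccccc1)(c1ccccc1)c1ccccc1.[Br-]
Why: Wittig methylenation, in which the non-stabilised ylide should add to the enal much faster than to the acetate and leave the (6E)-geometry untouched.

**Step 3**
Reactants: 3 (2E,6E)-3,7-dimethylnona-2,6,8-trien-1-yl acetate
Product: 4 (2E,6S,7S)-6,7-epoxy-3,7-dimethylnona-2,8-dien-1-yl acetate
Conditions: ent-Shi ketone (L-fructose-derived, 30 mol%), KHSO5 (as its triple salt), K2CO3, Bu4NHSO4, MeCN–CH2(OMe)2–aq. buffer pH 10.5, −10 °C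
Reagents that add atoms: potassium peroxymonosulfate, [K+].[O-]S(=O)(=O)OO
Why: Shi dioxirane epoxidation should attack the most electron-rich, trisubstituted C6=C7 bond of the diene through the spiro transition state (the allylic-acetate olefin and the vinyl group being less nucleophilic) and set both oxirane stereocentres, the ketone enantiomer being chosen for the (6S,7S) sense.

**Step 4**
Reactants: 4 (2E,6S,7S)-6,7-epoxy-3,7-dimethylnona-2,8-dien-1-yl acetate
Product: 5 (2E,6S,7S)-6,7-epoxy-3,7-dimethylnona-2,8-dien-1-ol
Conditions: K2CO3 (0.2 equiv), MeOH, 0 °C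
Reagents that add atoms: none
Why: Base-catalysed transesterification removes the acetate, and the vinyl oxirane should be stable to carbonate in methanol at 0 °C.

**Step 5**
Reactants: 5 (2E,6S,7S)-6,7-epoxy-3,7-dimethylnona-2,8-dien-1-ol
Product: 6 (2E,6S,7S)-6,7-epoxy-3,7-dimethylnona-2,8-dienal
Conditions: MnO2, CH2Cl2, rt
Reagents that add atoms: none
Why: Allylic oxidation with MnO2 should give the (E)-enal without touching the vinyl oxirane.

**Step 6**
Reactants: 6 (2E,6S,7S)-6,7-epoxy-3,7-dimethylnona-2,8-dienal; 7 ethyl penta-3,4-dienoate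
Product: 9 ethyl (3S,4R,5E,9S,10S)-3-ethenyl-9,10-epoxy-4-hydroxy-6,10-dimethyldodeca-5,11-dienoate (3,4-syn), via Z-allylborane 8 (not isolated)
Conditions: (+)-Ipc2BH [from (−)-α-pinene], THF, −40 °C (7 only); then 6, −78 °C; then HOCH2CH2NH2, Et2O
Reagents that add atoms: none
Why: Kinetic hydroboration of the terminal allene π-bond anti to the CH2CO2Et group should give the (Z)-γ-substituted allylborane, which adds to the aldehyde through a chair transition state to give the C6'/C7' syn adduct, the isopinocampheyl groups choosing the aldehyde Re face (allene hydroboration–allylboration).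

**Step 7**
Reactants: 9 syn-homoallylic alcohol
Product: 10 ethyl (3S,4R,5E,9S,10S)-4-(tert-butyldimethylsilyloxy)-3-ethenyl-9,10-epoxy-6,10-dimethyldodeca-5,11-dienoate
Conditions: TBSOTf, 2,6-lutidine (excess), CH2Cl2, −78 °C
Reagents that add atoms: tert-butyldimethylsilyl trifluoromethanesulfonate, CC(C)(C)[Si](C)(C)OS(=O)(=O)C(F)(F)F
Why: Low-temperature silylation caps the γ-hydroxy ester before it can lactonise and marks C6'–OH as distinct from the carbinol released later at C1'.

**Step 8**
Reactants: 10 silyl ether diene
Product: 11 ring ester of unit B, ethyl (4E,8Z)-6-(tert-butyldimethylsilyloxy)-1,10-epoxy-13-norgermacra-4,8-dien-12-oate (stereocentres as in 10)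
Conditions: second-generation Grubbs catalyst RuCl2(=CHPh)(PCy3)(H2IMes) (10 mol%), toluene (0.001 M), 80 °C
Reagents that add atoms: none
Why: Ring-closing metathesis should join the two monosubstituted vinyl groups (the trisubstituted C4'=C5' olefin is inert) with loss of ethylene, the (8'Z)-olefin being expected for a ten-membered ring that already contains an E-olefin and a trans-oxirane.

**Step 9**
Reactants: 11 ring ester of unit B
Product: 13 unit B lactone with epimeric C1' carbinol, (4E,9Z)-6-(tert-butyldimethylsilyloxy)-1-hydroxy-13-norgermacra-4,9-dien-12,8-olide (trans-fused; C6', C7', C8' as in the target; C1'–OH opposite to the target), via lithium carboxylate 12 (not isolated)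
Conditions: LiOH·H2O (1.05 equiv), THF–H2O, rt; evaporation, toluene azeotrope; Pd(PPh3)4 (5 mol%), THF–DMF, rt; aq. NH4Cl
Reagents that add atoms: lithium hydroxide, [Li+].[OH-]
Why: Saponification frees the C12' carboxylate; zerovalent palladium then ionises the ring vinyl oxirane anti to the C10'–O bond to a zwitterionic η3-allylpalladium (C8'–C9'–C10') bearing the C1' alkoxide, and the carboxylate attacks C8' on the face opposite to palladium, releasing the catalyst. The closest known reaction type is the Tsuji–Trost 1,4-addition of carboxylic acids to vinyl epoxides and the allylic lactonisation of carboxylates. The γ-lactone is closed 5-exo onto the allyl terminus C8', which forms the O–C8' bond. C8' is controlled by double inversion, so its new C–O bond lies on the face the oxirane oxygen left (relay from the Shi-set C10'), and the trans ring fusion follows because C7' (step 6) holds the CH2CO2 arm on that face. The step needs attack at C8' rather than C10' (which would give a seven-membered lactone at a quaternary carbon) and a (Z)-C9'=C10' olefin (C1' anti on the allyl): the two-atom tether on C7' should reach C8' only in the U-shaped oxirane conformer, and reversible re-ionisation of the allylic lactone should funnel material to the more stable trans-fused isomer. The C1' carbinol is released with its oxirane configuration, trans to the lactone oxygen across the olefin, and is corrected in step 10.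

**Step 10**
Reactants: 13 unit B lactone with epimeric C1' carbinol
Product: 15 unit B lactone with C1'–OH as in the target (6'-O-TBS), via 4-nitrobenzoate 14 (not isolated)
Conditions: PPh3, DIAD, 4-O2NC6H4CO2H, THF, 0 °C → rt; then K2CO3 (cat.), MeOH, 0 °C
Reagents that add atoms: 4-nitrobenzoic acid, OC(=O)c1ccc(cc1)[N+](=O)[O-]
Why: Mitsunobu inversion (SN2 displacement of the oxyphosphonium by the carboxylate, SN2' being disfavoured at C9' next to the ring-fusion carbon) followed by mild methanolysis should give the C1' configuration of the target.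

**Step 11**
Reactants: 15 unit B lactone alcohol
Product: 16 1',6'-bis(tert-butyldimethylsilyl) ether of the unit B lactone
Conditions: TBSOTf, 2,6-lutidine, CH2Cl2, −78 → 0 °C
Reagents that add atoms: tert-butyldimethylsilyl trifluoromethanesulfonate, CC(C)(C)[Si](C)(C)OS(=O)(=O)C(F)(F)F
Why: Silylation protects the C1' carbinol against the amide base of step 12 and the organozinc of step 19.

**Step 12**
Reactants: 16 bis-silyl lactone
Product: 17 α-(iodomethyl) lactone of unit B (C11' as in the target, C13' = CH2I)
Conditions: LiN(i-Pr)2, THF, −78 °C; CH2I2 (5 equiv), DMPU, −78 → −40 °C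
Reagents that add atoms: diiodomethane, ICI
Why: Alkylation of the lactone lithium enolate with diiodomethane should occur on the face anti to the C7'–C6' bond, setting C11' trans to the C7' substituent and installing C13' as a primary iodide (enolate alkylation).

**Step 13**
Reactants: 6 (2E,6S,7S)-6,7-epoxy-3,7-dimethylnona-2,8-dienal; 7 ethyl penta-3,4-dienoate
Product: 19 ethyl (3S,4S,5E,9S,10S)-3-ethenyl-9,10-epoxy-4-hydroxy-6,10-dimethyldodeca-5,11-dienoate (3,4-anti), via E-allylborane 18 (not isolated)
Conditions: (−)-Ipc2BH [from (+)-α-pinene], THF, −40 → 25 °C (7 only, equilibration); then 6, −78 °C; then HOCH2CH2NH2, Et2O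
Reagents that add atoms: none
Why: After 1,3-boratropic equilibration to the (E)-allylborane the same chair allylboration should give the C6/C7 anti adduct, the enantiomeric isopinocampheyl groups choosing the aldehyde Si face so that C7 is set as in step 6 and C6 is epimeric.

**Step 14**
Reactants: 19 anti-homoallylic alcohol
Product: 20 ethyl (3S,4S,5E,9S,10S)-4-(tert-butyldimethylsilyloxy)-3-ethenyl-9,10-epoxy-6,10-dimethyldodeca-5,11-dienoate
Conditions: TBSOTf, 2,6-lutidine (excess), CH2Cl2, −78 °C
Reagents that add atoms: tert-butyldimethylsilyl trifluoromethanesulfonate, CC(C)(C)[Si](C)(C)OS(=O)(=O)C(F)(F)F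
Why: Silylation as in step 7 blocks lactonisation onto C6–OH and keeps this oxygen distinct from the C1 carbinol that becomes the leaving group.

**Step 15**
Reactants: 20 silyl ether diene
Product: 21 ring ester of unit A, the C6 epimer of 11
Conditions: second-generation Grubbs catalyst RuCl2(=CHPh)(PCy3)(H2IMes) (10 mol%), toluene (0.001 M), 80 °C
Reagents that add atoms: none
Why: Ring-closing metathesis as in step 8 should give the (8Z)-cyclodecadiene with loss of ethylene.

**Step 16**
Reactants: 21 ring ester of unit A
Product: 23 unit A lactone, (4E,9Z)-6-(tert-butyldimethylsilyloxy)-1-hydroxy-13-norgermacra-4,9-dien-12,8-olide (C6, C7, C8 as in the target; C1–OH trans to the lactone oxygen across the olefin), via lithium carboxylate 22 (not isolated)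
Conditions: LiOH·H2O (1.05 equiv), THF–H2O, rt; evaporation, toluene azeotrope; Pd(PPh3)4 (5 mol%), THF–DMF, rt; aq. NH4Cl
Reagents that add atoms: lithium hydroxide, [Li+].[OH-]
Why: The same Tsuji–Trost lactonisation as in step 9 should set C8 and the (9Z)-olefin by double inversion from the oxirane and release the C1 carbinol in the configuration needed for substitution with inversion in step 19.

**Step 17**
Reactants: 23 unit A lactone
Product: 25 α-methylene lactone of unit A with free C1–OH, via iodomethyl lactone 24 (not isolated)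
Conditions: LiN(i-Pr)2 (2.2 equiv), THF, −78 °C; CH2I2, DMPU, −78 → −40 °C; then DBU, rt; aq. NH4Cl
Reagents that add atoms: diiodomethane, ICI
Why: The alkoxide–enolate dianion should be C-alkylated by diiodomethane, and DBU then removes HI to give the exocyclic olefin (two-stage α-methylenation by enolate alkylation and elimination).

**Step 18**
Reactants: 25 α-methylene lactone alcohol
Product: 26 C1 methyl carbonate of the unit A α-methylene lactone
Conditions: ClCO2Me, pyridine, CH2Cl2, 0 °C
Reagents that add atoms: methyl chloroformate, COC(=O)Cl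
Why: Acylation of the allylic C1 alcohol gives the carbonate leaving group for allylpalladium formation, with retention at C1.

**Step 19**
Reactants: 17 α-(iodomethyl) lactone of unit B; 26 C1 methyl carbonate of unit A
Product: 28 tris(tert-butyldimethylsilyl) ether of the target (6-O, 1'-O, 6'-O), via alkylzinc iodide 27 (not isolated)
Conditions: Zn dust (activated with Me3SiCl and BrCH2CH2Br), DMF, 25 °C (17 only); then 26, Pd2(dba)3 (2.5 mol%), P(2-furyl)3 (10 mol%), THF–DMF, 25 °C; aq. NH4Cl
Reagents that add atoms: none
Why: Proposed new method: zinc inserts into the primary C13'–I bond to give a β-zincio lactone with no β-leaving group; zerovalent palladium ionises the allylic carbonate anti to its leaving group (much faster than either allylic lactone C–O bond), the alkyl group passes from zinc to palladium, and reductive elimination delivers it to C1 from the palladium face, that is with overall inversion and at the less hindered allyl terminus (C9 is flanked by ring-fusion carbon C8), retaining the (9Z)-olefin; the closest known reaction types are the Negishi coupling of organozinc halides with allylic esters (inversion) and palladium-catalysed couplings of β-zincio esters with sp2 halides.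

**Step 20**
Reactants: 28 tris-silyl ether of the target
Product: 29 target CNP0307352.2
Conditions: HF·pyridine, pyridine, THF, 0 °C → rt
Reagents that add atoms: none
Why: Buffered fluoride desilylation should cleave the three secondary silyl ethers without base-mediated addition to the α-methylene lactone or lactone migration.

**Compound list**
1 | geranyl acetate, (2E)-3,7-dimethylocta-2,6-dien-1-yl acetate | CC(=O)OC/C=C(\C)CCC=C(C)C | starting material
2 | (2E,6E)-3,7-dimethyl-8-oxoocta-2,6-dien-1-yl acetate | CC(=O)OC/C=C(\C)CC/C=C(\C)C=O | intermediate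
3 | (2E,6E)-3,7-dimethylnona-2,6,8-trien-1-yl acetate | CC(=O)OC/C=C(\C)CC/C=C(\C)C=C | intermediate
4 | (2E,6S,7S)-6,7-epoxy-3,7-dimethylnona-2,8-dien-1-yl acetate | CC(=O)OC/C=C(\C)CC[C@@H]1O[C@@]1(C)C=C | intermediate
5 | (2E,6S,7S)-6,7-epoxy-3,7-dimethylnona-2,8-dien-1-ol | OC/C=C(\C)CC[C@@H]1O[C@@]1(C)C=C | intermediate
6 | (2E,6S,7S)-6,7-epoxy-3,7-dimethylnona-2,8-dienal | O=C/C=C(\C)CC[C@@H]1O[C@@]1(C)C=C | intermediate
7 | ethyl penta-3,4-dienoate | CCOC(=O)CC=C=C | starting material
8 | (Z)-(5-ethoxy-5-oxopent-2-en-1-yl)diisopinocampheylborane, Ipc from (−)-α-pinene | CCOC(=O)C/C=C\CB([C@H]1C[C@H]2C[C@@H]([C@@H]1C)C2(C)C)[C@H]1C[C@H]2C[C@@H]([C@@H]1C)C2(C)C | intermediate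
9 | ethyl (3S,4R,5E,9S,10S)-3-ethenyl-9,10-epoxy-4-hydroxy-6,10-dimethyldodeca-5,11-dienoate | CCOC(=O)C[C@@H](C=C)[C@@H](O)/C=C(\C)CC[C@@H]1O[C@@]1(C)C=C | intermediate
10 | 4-O-TBS ether of 9 | CCOC(=O)C[C@@H](C=C)[C@@H](O[Si](C)(C)C(C)(C)C)/C=C(\C)CC[C@@H]1O[C@@]1(C)C=C | intermediate
11 | ring ester of unit B, ethyl (4E,8Z)-6-(TBS-oxy)-1,10-epoxy-13-norgermacra-4,8-dien-12-oate | CCOC(=O)C[C@H]1/C=C\[C@]2(C)O[C@H]2CC/C(C)=C/[C@@H]1O[Si](C)(C)C(C)(C)C | intermediate
12 | lithium carboxylate of 11 | [Li+].[O-]C(=O)C[C@H]1/C=C\[C@]2(C)O[C@H]2CC/C(C)=C/[C@@H]1O[Si](C)(C)C(C)(C)C | intermediate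
13 | unit B lactone, (4E,9Z)-6-(TBS-oxy)-1-hydroxy-13-norgermacra-4,9-dien-12,8-olide, C1'–OH epimeric to the target | C1C(=O)O[C@@H]2/C=C(/C)[C@@H](O)CC/C(C)=C/[C@H](O[Si](C)(C)C(C)(C)C)[C@@H]12 | intermediate
14 | 1'-O-(4-nitrobenzoate) of the unit B lactone, C1' inverted | C1C(=O)O[C@@H]2/C=C(/C)[C@H](OC(=O)c3ccc(cc3)[N+](=O)[O-])CC/C(C)=C/[C@H](O[Si](C)(C)C(C)(C)C)[C@@H]12 | intermediate
15 | unit B lactone with C1'–OH as in the target (6'-O-TBS) | C1C(=O)O[C@@H]2/C=C(/C)[C@H](O)CC/C(C)=C/[C@H](O[Si](C)(C)C(C)(C)C)[C@@H]12 | intermediate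
16 | 1',6'-bis-TBS ether of the unit B lactone | C1C(=O)O[C@@H]2/C=C(/C)[C@H](O[Si](C)(C)C(C)(C)C)CC/C(C)=C/[C@H](O[Si](C)(C)C(C)(C)C)[C@@H]12 | intermediate
17 | α-(iodomethyl) lactone of unit B (C11' as in the target) | IC[C@@H]1C(=O)O[C@@H]2/C=C(/C)[C@H](O[Si](C)(C)C(C)(C)C)CC/C(C)=C/[C@H](O[Si](C)(C)C(C)(C)C)[C@@H]12 | intermediate
18 | (E)-(5-ethoxy-5-oxopent-2-en-1-yl)diisopinocampheylborane, Ipc from (+)-α-pinene | CCOC(=O)C/C=C/CB([C@@H]1C[C@@H]2C[C@H]([C@H]1C)C2(C)C)[C@@H]1C[C@@H]2C[C@H]([C@H]1C)C2(C)C | intermediate
19 | ethyl (3S,4S,5E,9S,10S)-3-ethenyl-9,10-epoxy-4-hydroxy-6,10-dimethyldodeca-5,11-dienoate | CCOC(=O)C[C@@H](C=C)[C@H](O)/C=C(\C)CC[C@@H]1O[C@@]1(C)C=C | intermediate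
20 | 4-O-TBS ether of 19 | CCOC(=O)C[C@@H](C=C)[C@H](O[Si](C)(C)C(C)(C)C)/C=C(\C)CC[C@@H]1O[C@@]1(C)C=C | intermediate
21 | ring ester of unit A (C6 epimer of 11) | CCOC(=O)C[C@H]1/C=C\[C@]2(C)O[C@H]2CC/C(C)=C/[C@H]1O[Si](C)(C)C(C)(C)C | intermediate
22 | lithium carboxylate of 21 | [Li+].[O-]C(=O)C[C@H]1/C=C\[C@]2(C)O[C@H]2CC/C(C)=C/[C@H]1O[Si](C)(C)C(C)(C)C | intermediate
23 | unit A lactone, (4E,9Z)-6-(TBS-oxy)-1-hydroxy-13-norgermacra-4,9-dien-12,8-olide (C6 epimer of 13) | C1C(=O)O[C@@H]2/C=C(/C)[C@@H](O)CC/C(C)=C/[C@@H](O[Si](C)(C)C(C)(C)C)[C@@H]12 | intermediate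
24 | α-(iodomethyl) lactone of unit A | IC[C@@H]1C(=O)O[C@@H]2/C=C(/C)[C@@H](O)CC/C(C)=C/[C@@H](O[Si](C)(C)C(C)(C)C)[C@@H]12 | intermediate
25 | α-methylene lactone of unit A, (4E,9Z)-6-(TBS-oxy)-1-hydroxygermacra-4,9,11(13)-trien-12,8-olide | C=C1C(=O)O[C@@H]2/C=C(/C)[C@@H](O)CC/C(C)=C/[C@@H](O[Si](C)(C)C(C)(C)C)[C@@H]12 | intermediate
26 | C1 methyl carbonate of 25 | C=C1C(=O)O[C@@H]2/C=C(/C)[C@@H](OC(=O)OC)CC/C(C)=C/[C@@H](O[Si](C)(C)C(C)(C)C)[C@@H]12 | intermediate
27 | alkylzinc iodide from 17 (C13'–ZnI) | I[Zn]C[C@@H]1C(=O)O[C@@H]2/C=C(/C)[C@H](O[Si](C)(C)C(C)(C)C)CC/C(C)=C/[C@H](O[Si](C)(C)C(C)(C)C)[C@@H]12 | intermediate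
28 | 6,1',6'-tris-TBS ether of the target | C=C1C(=O)O[C@@H]2/C=C(/C)[C@H](C[C@@H]3C(=O)O[C@@H]4/C=C(/C)[C@H](O[Si](C)(C)C(C)(C)C)CC/C(C)=C/[C@H](O[Si](C)(C)C(C)(C)C)[C@@H]34)CC/C(C)=C/[C@@H](O[Si](C)(C)C(C)(C)C)[C@@H]12 | intermediate
29 | CNP0307352.2 | C=C1C(=O)O[C@@H]2/C=C(/C)[C@H](C[C@@H]3C(=O)O[C@@H]4/C=C(/C)[C@H](O)CC/C(C)=C/[C@H](O)[C@@H]34)CC/C(C)=C/[C@@H](O)[C@@H]12 | target

**Totals**
Total step count: 20. Longest linear sequence: 14 steps (steps 1–12, 19, 20).

**Steps most likely to fail**

Step 19 (carries the label). The allyl group may pass from palladium to zinc, or β-hydride elimination may occur from the alkyl(allyl)palladium intermediate; either would reduce or eliminate the unit A allyl system and waste the zinc reagent. Inversion may also be eroded by palladium–palladium exchange. The fallback leaves two-electron transmetallation for a radical cross-electrophile coupling, a known reaction type (nickel-catalysed reductive allylation of alkyl iodides). Iodide 17 and carbonate 26 are combined directly with NiBr2·dme, 4,4'-di-tert-butyl-2,2'-bipyridine and manganese powder in DMA. The C13' radical should be captured at the less hindered C1 terminus of the allylnickel species, with the C1 configuration set by the ring face and not by inversion. This fallback sets out from 17 and 26, returns at 28 and makes no new compound (F0).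

Step 9 (key step). Ionisation may run through the extended oxirane conformer (C1' syn on the allyl), which would give the (9E)-olefin with the cis-fused C8' epimer; competing 1,2-addition is also possible. The fallback activates the olefin electrophilically instead of ionising the oxirane. It sets out from carboxylate 12: iodolactonisation (I2, NaHCO3, MeCN, 0 °C) should add the carboxylate to C8' and iodine to C9' in anti fashion to give the iodo-oxirane lactone F1. Zinc dust (EtOH, NH4Cl) then removes iodide with anti-periplanar opening of the C10'–O bond, which fixes the (9Z)-olefin and frees the C1' carbinol. The route is rejoined at 13.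

Step 8. Oligomerisation may outrun closure of the ten-membered ring, or the hindered olefin on the quaternary oxirane carbon may fail to engage. The fallback ties the two olefin-bearing arms to a temporary five-membered ring before metathesis. It sets out from 9: acid-catalysed lactonisation (PPTS, benzene, reflux) gives the trans-4,5-disubstituted γ-lactone F2. Ring-closing metathesis on this pre-organised diene gives the bicyclic 12,6-lactone F3. LiOH opens it to the lithium hydroxy-carboxylate F4. TBSOTf–2,6-lutidine silylates both oxygens to the silyl ether silyl ester F5, and LiOH (THF–H2O) cleaves only the silyl ester. The route is rejoined at 12.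

**Further compounds**
F0 | step 19 | none | none
F1 | step 9 | iodo-oxirane lactone of unit B (O–C8' and I–C9' anti, 1',10'-oxirane intact, 6'-O-TBS) | C1C(=O)O[C@@H]2[C@@H](I)[C@]3(C)O[C@H]3CC/C(C)=C/[C@H](O[Si](C)(C)C(C)(C)C)[C@@H]12
F2 | step 8 | trans-4-ethenyl-5-alkenyl γ-lactone from 9 (12,6-lactone, acyclic diene) | C=C[C@@H]1CC(=O)O[C@H]1/C=C(\C)CC[C@@H]2O[C@@]2(C)C=C
F3 | step 8 | bicyclic 12,6-lactone, (4E,8Z)-1,10-epoxy-13-norgermacra-4,8-dien-12,6-olide | O=C1C[C@H]2/C=C\[C@]3(C)O[C@H]3CC/C(C)=C/[C@@H]2O1
F4 | step 8 | lithium (4E,8Z)-1,10-epoxy-6-hydroxy-13-norgermacra-4,8-dien-12-oate | [Li+].[O-]C(=O)C[C@H]1/C=C\[C@]2(C)O[C@H]2CC/C(C)=C/[C@@H]1O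
F5 | step 8 | tert-butyldimethylsilyl ester of the 6-O-TBS ring acid | CC(C)(C)[Si](C)(C)OC(=O)C[C@H]1/C=C\[C@]2(C)O[C@H]2CC/C(C)=C/[C@@H]1O[Si](C)(C)C(C)(C)C
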